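## Retrosynthetic overview

1. Target 24 is traced back to the bis-MOM hydroquinone 22. The central quinone ring is bought as quinone 1, carried as a protected arene, and oxidised in the last step.
2. The bond from the central ring to C3 of indole B (the 7-prenylindole) is cut as a Suzuki-Miyaura coupling of bromide 14 with boronate 20. Both rings of indole B come from 7-bromoindole 15.
3. Indole A (the indole without prenyl) is cut at N1-C7a. This bond forms by C-H amination from a vinylnitrene, generated from the 2-azido-1,1-diarylethene 12 through its 2H-azirine.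
4. The structural feature used is that C3 of indole A sits on the central six-membered ring, whose six carbons all carry O, Br or C and no hydrogen. The nitrogen on the future C2 therefore finds an ortho C-H only on the phenyl ring that becomes C3a-C7a.
5. Compound 12 is assembled from dibromide 4 (as aryllithium 6), 2-chloroacetophenone 5 and NaN3 8. The only ring formed in the route is the pyrrole ring of indole A (step 7); all other rings are purchased.

Key step: step 7

Assumption: step 6 is expected to give both alkene isomers, so 12 is named and drawn as the E isomer (phenyl cis to azide) and the mixture is carried on, because both isomers lose N2 to the same azirine 13; compounds 7, 9, 10, 11 and 13 are racemic, their single centre is gone after step 7, and the target has no stereocentre.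

## Route

Step 1
Reactants: 1 2,5-dimethoxy-1,4-benzoquinone
Product: 2 2,5-dibromo-3,6-dimethoxy-1,4-benzoquinone
Conditions: Br2 (2.3 equiv), NaOAc (2.5 equiv), AcOH, rt
Reagents that add atoms: bromine, BrBr
Why: Each ring C-H is the nucleophilic alpha carbon of a vinylogous ester, so electrophilic bromination by addition-elimination substitutes both positions, while acetate takes up the HBr that could cleave the enol ethers.

Step 2
Reactants: 2 2,5-dibromo-3,6-dimethoxy-1,4-benzoquinone
Product: 3 2,5-dibromo-3,6-dimethoxybenzene-1,4-diol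
Conditions: Na2S2O4 (3 equiv), EtOAc/H2O, rt, argon
Reagents that add atoms: none
Why: Dithionite reduction of a quinone to its hydroquinone is a fast two-electron transfer that leaves the C-Br bonds and methyl ethers untouched.

Step 3
Reactants: 3 2,5-dibromo-3,6-dimethoxybenzene-1,4-diol
Product: 4 1,4-dibromo-2,5-dimethoxy-3,6-bis(methoxymethoxy)benzene
Conditions: MOMCl (3 equiv), iPr2NEt (4 equiv), CH2Cl2, 0 °C to rt, argon
Reagents that add atoms: chloromethyl methyl ether, COCCl
Why: O-alkylation of the two acidic phenols with the very reactive alpha-chloro ether (Williamson-type acetal formation) proceeds under amine base, which avoids the air-sensitive hydroquinone dianion.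

Step 4
Reactants: 4 1,4-dibromo-2,5-dimethoxy-3,6-bis(methoxymethoxy)benzene; 5 2-chloroacetophenone
Product: 7 rac-1-[4-bromo-2,5-dimethoxy-3,6-bis(methoxymethoxy)phenyl]-2-chloro-1-phenylethan-1-ol, via aryllithium 6 (not isolated)
Conditions: n-BuLi (1.0 equiv), THF, -78 °C, 20 min; 5 in THF, -78 °C, 1 h; AcOH/THF quench at -78 °C
Reagents that add atoms: none
Why: Bromine-lithium exchange stops at the monolithio stage because a second exchange would put two carbanions on one ring, and 1,2-addition of an organolithium to the activated carbonyl of an alpha-chloro ketone at -78 °C is faster than enolisation, with the cold acid quench preventing closure to the epoxide; the new carbinol centre forms racemic and is removed in step 6.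

Step 5
Reactants: 7 rac-1-[4-bromo-2,5-dimethoxy-3,6-bis(methoxymethoxy)phenyl]-2-chloro-1-phenylethan-1-ol; 8 sodium azide
Product: 10 rac-2-azido-1-[4-bromo-2,5-dimethoxy-3,6-bis(methoxymethoxy)phenyl]-1-phenylethan-1-ol, via diaryloxirane 9 (not isolated)
Conditions: NaN3 (3 equiv), K2CO3 (1.2 equiv), DMF/H2O 9:1, 60 °C
Reagents that add atoms: none
Why: Carbonate closes the chlorohydrin to the oxirane (intramolecular Williamson reaction) and azide opens it by SN2 attack at the CH2 terminus, the only accessible carbon next to the fully substituted diaryl centre, while the aryl bromide is inert to azide in the absence of copper.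

Step 6
Reactants: 10 rac-2-azido-1-[4-bromo-2,5-dimethoxy-3,6-bis(methoxymethoxy)phenyl]-1-phenylethan-1-ol
Product: 12 (E)-1-(2-azido-1-phenylethenyl)-4-bromo-2,5-dimethoxy-3,6-bis(methoxymethoxy)benzene, via tertiary mesylate 11 (not isolated)
Conditions: MsCl (2 equiv), Et3N (5 equiv), CH2Cl2, 0 °C to rt, dark
Reagents that add atoms: none
Why: The doubly benzylic tertiary mesylate ionises at or below room temperature and triethylamine removes one of the only beta hydrogens (CH2N3) in an E1-type dehydration, under basic conditions that spare the MOM acetals and stay far below the decomposition temperature of the vinyl azide.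

Step 7
Reactants: 12 (E)-1-(2-azido-1-phenylethenyl)-4-bromo-2,5-dimethoxy-3,6-bis(methoxymethoxy)benzene
Product: 14 3-[4-bromo-2,5-dimethoxy-3,6-bis(methoxymethoxy)phenyl]-1H-indole, via 2H-azirine 13 (not isolated)
Conditions: Rh2(O2CC3F7)4 (5 mol %), 4 Å MS, toluene (0.05 M), 80 to 105 °C, argon
Reagents that add atoms: none
Why: Loss of N2 from either alkene isomer of 12 gives the racemic 2,2-diaryl-2H-azirine 13, whose C2-N single bond reopens, thermally or on coordination to the Lewis acidic dirhodium core, to a vinylnitrene or rhodium nitrenoid on the carbon that becomes C2. The nitrogen then bonds to an ortho carbon of the phenyl ring in a five-membered, six-electron electrocyclic closure over N1, C2, C3, C3a and C7a, and a hydrogen shift from C7a to N1 restores aromaticity and completes the pyrrole ring of indole A. The closest known reaction type is the Hemetsberger-Knittel indole synthesis with its dirhodium carboxylate-catalysed variant, together with the isomerisation of 2-aryl-2H-azirines to indoles. No stereocentre is created, and the centre of 13 vanishes when the ring opens. The selectivity required is between the two aryl groups, and the substrate settles it: both ortho carbons of the hexasubstituted ring carry oxygen, so closure there cannot rearomatise and reverts through 13, whereas phenyl offers two equivalent ortho C-H bonds. The catalyst keeps the temperature low enough to favour closure over the 1,2-hydrogen shift at C2 that leads to a nitrile, and the C-Br bond and MOM acetals are inert under these neutral conditions.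

Step 8
Reactants: 15 7-bromo-1H-indole; 16 tributyl(3-methylbut-2-en-1-yl)stannane
Product: 17 7-(3-methylbut-2-en-1-yl)-1H-indole
Conditions: Pd(PPh3)4 (5 mol %), DMF, 100 °C, argon
Reagents that add atoms: none
Why: This is a Stille coupling of an aryl bromide with an allylic stannane, in which reductive elimination at the unsubstituted CH2 terminus of the prenyl-palladium intermediate gives the linear prenyl arene and the free N-H is tolerated.

Step 9
Reactants: 17 7-(3-methylbut-2-en-1-yl)-1H-indole
Product: 18 3-iodo-7-(3-methylbut-2-en-1-yl)-1H-indole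
Conditions: NIS (1.05 equiv), DMF, 0 °C, dark; used without purification
Reagents that add atoms: N-iodosuccinimide, O=C1CCC(=O)N1I
Why: Electrophilic aromatic iodination occurs at C3, the enamine-like and by far most nucleophilic carbon of the indole, faster than iodonium transfer to the trisubstituted alkene.

Step 10
Reactants: 18 3-iodo-7-(3-methylbut-2-en-1-yl)-1H-indole
Product: 19 tert-butyl 3-iodo-7-(3-methylbut-2-en-1-yl)indole-1-carboxylate
Conditions: Boc2O (1.3 equiv), DMAP (0.1 equiv), CH2Cl2, rt
Reagents that add atoms: di-tert-butyl dicarbonate, CC(C)(C)OC(=O)OC(=O)OC(C)(C)C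
Why: DMAP-catalysed N-acylation with Boc2O stabilises the 3-iodoindole and later slows protodeboronation, and 7-substituted indoles accept the group despite the peri contact.

Step 11
Reactants: 19 tert-butyl 3-iodo-7-(3-methylbut-2-en-1-yl)indole-1-carboxylate
Product: 20 tert-butyl 7-(3-methylbut-2-en-1-yl)-3-(4,4,5,5-tetramethyl-1,3,2-dioxaborolan-2-yl)indole-1-carboxylate
Conditions: B2pin2 (1.3 equiv), PdCl2(dppf) (5 mol %), KOAc (3 equiv), dioxane, 80 °C
Reagents that add atoms: bis(pinacolato)diboron, CC1(C)OB(OC1(C)C)B1OC(C)(C)C(C)(C)O1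
Why: Miyaura borylation proceeds by oxidative addition to the C3-I bond, acetate-assisted transmetalation with B2pin2 and reductive elimination, under a weak base that leaves the Boc group and the prenyl alkene alone.

Step 12
Reactants: 14 3-[4-bromo-2,5-dimethoxy-3,6-bis(methoxymethoxy)phenyl]-1H-indole; 20 tert-butyl 7-(3-methylbut-2-en-1-yl)-3-(4,4,5,5-tetramethyl-1,3,2-dioxaborolan-2-yl)indole-1-carboxylate
Product: 21 tert-butyl 3-[4-(1H-indol-3-yl)-2,5-dimethoxy-3,6-bis(methoxymethoxy)phenyl]-7-(3-methylbut-2-en-1-yl)indole-1-carboxylate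
Conditions: 20 (1.5 equiv), Pd(OAc)2 (5 mol %), SPhos (10 mol %), K3PO4 (3 equiv), toluene/H2O 10:1, 90 °C, argon
Reagents that add atoms: none
Why: In this Suzuki-Miyaura coupling the bulky electron-rich biarylphosphine drives oxidative addition into the electron-rich C-Br bond flanked by two alkoxy groups and promotes reductive elimination of the hindered biaryl, under conditions that tolerate a free indole N-H, MOM acetals and the alkene.

Step 13
Reactants: 21 tert-butyl 3-[4-(1H-indol-3-yl)-2,5-dimethoxy-3,6-bis(methoxymethoxy)phenyl]-7-(3-methylbut-2-en-1-yl)indole-1-carboxylate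
Product: 22 3-[4-(1H-indol-3-yl)-2,5-dimethoxy-3,6-bis(methoxymethoxy)phenyl]-7-(3-methylbut-2-en-1-yl)-1H-indole
Conditions: NaOMe (0.5 equiv), MeOH/THF, rt
Reagents that add atoms: none
Why: Methoxide attacks the carbamate carbonyl and expels the stabilised indolyl anion (transesterification-type cleavage of an N-acyl azole), a basic method chosen because acid would endanger the prenyl group and the MOM acetals at this stage.

Step 14
Reactants: 22 3-[4-(1H-indol-3-yl)-2,5-dimethoxy-3,6-bis(methoxymethoxy)phenyl]-7-(3-methylbut-2-en-1-yl)-1H-indole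
Product: 23 2-(1H-indol-3-yl)-3,6-dimethoxy-5-[7-(3-methylbut-2-en-1-yl)-1H-indol-3-yl]benzene-1,4-diol
Conditions: ZnBr2 (2.5 equiv), n-PrSH (5 equiv), CH2Cl2, 0 °C, 15 min, argon; degassed aq NaHCO3 work-up, thiol removed in vacuo
Reagents that add atoms: none
Why: In this Lewis acid-assisted acetal cleavage ZnBr2 ionises the phenolic MOM ethers and the soft thiol traps the methoxymethyl cation before it can alkylate an indole, a fast and nearly neutral method that should spare the prenyl alkene and the aryl methyl ethers.

Step 15
Reactants: 23 2-(1H-indol-3-yl)-3,6-dimethoxy-5-[7-(3-methylbut-2-en-1-yl)-1H-indol-3-yl]benzene-1,4-diol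
Product: 24 3-(1H-indol-3-yl)-2,5-dimethoxy-6-[7-(3-methylbut-2-en-1-yl)-1H-indol-3-yl]cyclohexa-2,5-diene-1,4-dione
Conditions: air (O2), EtOAc/sat. aq NaHCO3, rt, vigorous stirring
Reagents that add atoms: none
Why: Autoxidation of a hydroquinone carrying four donor substituents is easy in air under mildly basic conditions, has water as its only coproduct and stops at the fully substituted quinone.

## Compound list

1 | 2,5-dimethoxy-1,4-benzoquinone | COC1=CC(=O)C(OC)=CC1=O | starting material
2 | 2,5-dibromo-3,6-dimethoxy-1,4-benzoquinone | COC1=C(Br)C(=O)C(OC)=C(Br)C1=O | intermediate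
3 | 2,5-dibromo-3,6-dimethoxybenzene-1,4-diol | COc1c(Br)c(O)c(OC)c(Br)c1O | intermediate
4 | 1,4-dibromo-2,5-dimethoxy-3,6-bis(methoxymethoxy)benzene | COCOc1c(Br)c(OC)c(OCOC)c(Br)c1OC | intermediate
5 | 2-chloroacetophenone | O=C(CCl)c1ccccc1 | starting material
6 | [4-bromo-2,5-dimethoxy-3,6-bis(methoxymethoxy)phenyl]lithium (not isolated) | COCOc1c(Br)c(OC)c(OCOC)c([Li])c1OC | intermediate
7 | rac-1-[4-bromo-2,5-dimethoxy-3,6-bis(methoxymethoxy)phenyl]-2-chloro-1-phenylethan-1-ol | COCOc1c(Br)c(OC)c(OCOC)c(C(O)(CCl)c2ccccc2)c1OC | intermediate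
8 | sodium azide | [Na+].[N-]=[N+]=[N-] | starting material
9 | rac-2-[4-bromo-2,5-dimethoxy-3,6-bis(methoxymethoxy)phenyl]-2-phenyloxirane (not isolated) | COCOc1c(Br)c(OC)c(OCOC)c(C2(CO2)c3ccccc3)c1OC | intermediate
10 | rac-2-azido-1-[4-bromo-2,5-dimethoxy-3,6-bis(methoxymethoxy)phenyl]-1-phenylethan-1-ol | COCOc1c(Br)c(OC)c(OCOC)c(C(O)(CN=[N+]=[N-])c2ccccc2)c1OC | intermediate
11 | rac-2-azido-1-[4-bromo-2,5-dimethoxy-3,6-bis(methoxymethoxy)phenyl]-1-phenylethyl methanesulfonate (not isolated) | COCOc1c(Br)c(OC)c(OCOC)c(C(CN=[N+]=[N-])(OS(C)(=O)=O)c2ccccc2)c1OC | intermediate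
12 | (E)-1-(2-azido-1-phenylethenyl)-4-bromo-2,5-dimethoxy-3,6-bis(methoxymethoxy)benzene | COCOc1c(Br)c(OC)c(OCOC)c(/C(c2ccccc2)=C/N=[N+]=[N-])c1OC | intermediate
13 | rac-2-[4-bromo-2,5-dimethoxy-3,6-bis(methoxymethoxy)phenyl]-2-phenyl-2H-azirine (not isolated) | COCOc1c(Br)c(OC)c(OCOC)c(C2(c3ccccc3)C=N2)c1OC | intermediate
14 | 3-[4-bromo-2,5-dimethoxy-3,6-bis(methoxymethoxy)phenyl]-1H-indole | COCOc1c(Br)c(OC)c(OCOC)c(-c2c[nH]c3ccccc23)c1OC | intermediate
15 | 7-bromo-1H-indole | Brc1cccc2cc[nH]c12 | starting material
16 | tributyl(3-methylbut-2-en-1-yl)stannane | CCCC[Sn](CCCC)(CCCC)CC=C(C)C | starting material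
17 | 7-(3-methylbut-2-en-1-yl)-1H-indole | CC(C)=CCc1cccc2cc[nH]c12 | intermediate
18 | 3-iodo-7-(3-methylbut-2-en-1-yl)-1H-indole | Ic1c[nH]c2c(CC=C(C)C)cccc12 | intermediate
19 | tert-butyl 3-iodo-7-(3-methylbut-2-en-1-yl)indole-1-carboxylate | Ic1cn(C(=O)OC(C)(C)C)c2c(CC=C(C)C)cccc12 | intermediate
20 | tert-butyl 7-(3-methylbut-2-en-1-yl)-3-(4,4,5,5-tetramethyl-1,3,2-dioxaborolan-2-yl)indole-1-carboxylate | CC(C)=CCc1cccc2c(B3OC(C)(C)C(C)(C)O3)cn(C(=O)OC(C)(C)C)c12 | intermediate
21 | tert-butyl 3-[4-(1H-indol-3-yl)-2,5-dimethoxy-3,6-bis(methoxymethoxy)phenyl]-7-(3-methylbut-2-en-1-yl)indole-1-carboxylate | COCOc1c(-c2cn(C(=O)OC(C)(C)C)c3c(CC=C(C)C)cccc23)c(OC)c(OCOC)c(-c2c[nH]c3ccccc23)c1OC | intermediate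
22 | 3-[4-(1H-indol-3-yl)-2,5-dimethoxy-3,6-bis(methoxymethoxy)phenyl]-7-(3-methylbut-2-en-1-yl)-1H-indole | COCOc1c(-c2c[nH]c3c(CC=C(C)C)cccc23)c(OC)c(OCOC)c(-c2c[nH]c3ccccc23)c1OC | intermediate
23 | 2-(1H-indol-3-yl)-3,6-dimethoxy-5-[7-(3-methylbut-2-en-1-yl)-1H-indol-3-yl]benzene-1,4-diol | COc1c(O)c(-c2c[nH]c3c(CC=C(C)C)cccc23)c(OC)c(O)c1-c4c[nH]c5ccccc45 | intermediate
24 | 3-(1H-indol-3-yl)-2,5-dimethoxy-6-[7-(3-methylbut-2-en-1-yl)-1H-indol-3-yl]cyclohexa-2,5-diene-1,4-dione (CNP0256613.0) | COC1=C(c2c[nH]c3ccccc23)C(=O)C(OC)=C(c2c[nH]c3c(CC=C(C)C)cccc23)C1=O | target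

## Step count

Total step count: 15.
Longest linear sequence: 11 (steps 1 to 7, then 12 to 15). The indole B branch (steps 8 to 11) joins at step 12.

## Steps most likely to fail

**Step 7.** The hydrogen on the future C2 may migrate within the azirine/nitrene manifold (isomerisation to a nitrile). Alternatively, the C3-unsubstituted azirine may oligomerise before the nitrogen reaches the phenyl ortho position.
The fallback sets out from 4 and comes back at 14. It gives up ring construction and attaches a ready-made indole. Dibromide 4, used in excess to hold the reaction at one coupling, is joined with commercial tert-butyl 3-(4,4,5,5-tetramethyl-1,3,2-dioxaborolan-2-yl)indole-1-carboxylate under Pd(OAc)2, SPhos and K3PO4 in toluene/H2O. This gives tert-butyl 3-[4-bromo-2,5-dimethoxy-3,6-bis(methoxymethoxy)phenyl]indole-1-carboxylate F1. Methanolysis of the carbamate with NaOMe in MeOH/THF then gives 14, and unreacted 4 is recovered.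

**Step 12.** Oxidative addition into the electron-rich, doubly ortho-oxygenated C-Br bond may be slower than protodeboronation and premature Boc loss of the indolylboronate.
The fallback sets out from 14 (with iodide 19 as partner) and comes back at 21. It reverses the polarity of the coupling. Treating 14 with n-BuLi (2.1 equiv) in THF at -78 °C removes the N-H proton and exchanges the bromine, giving the N,C-dilithio derivative of 14 F2. ZnCl2 (2.2 equiv) converts this into the bis(chlorozinc) derivative F3. Negishi coupling of F3 with 19 under Pd(OAc)2 and SPhos in THF at 50 °C gives 21 after aqueous work-up. Oxidative addition now takes place at the unhindered and reactive C3-I bond, and no boronate is involved.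

**Step 4.** Proton transfer from the acidic CH2Cl group to the hindered aryllithium (enolisation) may outrun carbonyl addition and return debrominated arene.
The fallback sets out from 4 and comes back at 9. It uses a carbonyl partner without alpha hydrogens. Aryllithium 6, made from 4 as in step 4, is acylated with N-methoxy-N-methylbenzamide to give [4-bromo-2,5-dimethoxy-3,6-bis(methoxymethoxy)phenyl](phenyl)methanone F4. Corey-Chaykovsky methylene transfer with trimethylsulfonium iodide and NaH in DMSO/THF converts the ketone into oxirane 9. Crude 9 is opened with NaN3 under the conditions of step 5 to give 10.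

## Further compounds

F1 | step 7 | tert-butyl 3-[4-bromo-2,5-dimethoxy-3,6-bis(methoxymethoxy)phenyl]indole-1-carboxylate | COCOc1c(Br)c(OC)c(OCOC)c(-c2cn(C(=O)OC(C)(C)C)c3ccccc23)c1OC
F2 | step 12 | N,C-dilithio derivative of 14 | COCOc1c([Li])c(OC)c(OCOC)c(-c2cn([Li])c3ccccc23)c1OC
F3 | step 12 | bis(chlorozinc) derivative | COCOc1c([Zn]Cl)c(OC)c(OCOC)c(-c2cn([Zn]Cl)c3ccccc23)c1OC
F4 | step 4 | [4-bromo-2,5-dimethoxy-3,6-bis(methoxymethoxy)phenyl](phenyl)methanone | COCOc1c(Br)c(OC)c(OCOC)c(C(=O)c2ccccc2)c1OC
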